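A direct plan would close ring C last, through the C3–C4 bond. The propargylic alcohol A1, which would carry ring B and the prenyl carbons as an enyne, would be joined by Mitsunobu etherification to the salicylaldehyde A2. The ether A3 would undergo carbene-catalysed intramolecular hydroacylation of its alkyne and a base-induced double-bond shift to the protected 5,7-dimethoxyflavone A4, and a Lewis acid would free the three phenols. Its weakest steps would be:
- the etherification, because a carbinol that is both propargylic and benzylic to an electron-rich arene would ionise, so that allenyl ethers and elimination would compete;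
- the hydroacylation, because an electron-rich, doubly ortho-substituted aldehyde would form the acyl anion equivalent slowly and an unactivated enyne would accept it poorly;
- the final step, because the Lewis acid would have to cleave the methyl ether at O5 but not at O7, and two acetals, beside an acid-sensitive prenyl group.

The new route would make ring A last, from a monocyclic γ-pyrone. The key step is a photochemical Danheiser benzannulation of a 6-diazoacetyl-2-aryl-3-prenyl-4-pyranone with methoxyacetylene. Wolff rearrangement, ketene–alkyne [2+2] cycloaddition, four-electron ring opening and six-electron electrocyclisation onto the pyranone would form the ring A bonds C5–C6, C7–C8 and C4a–C5 (flavone numbering) in one operation. It exploits the pattern of ring A: the ketene carbonyl becomes the free O5–H peri to C4=O, the alkyne brings O7–Me, and C6 and C8 carry hydrogen. Ring C would come from a triketone cyclodehydration, so no etherification at a propargylic carbinol, no hydroacylation and no O-demethylation remain.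

Key step: step 8

Remark: the target has no stereogenic element; the stereocentres of 6, 14 and 16 are transient, so these compounds would be racemic.

Step 1
Reactants: 1 6-methylhept-5-en-2-one; 2 diethyl oxalate
Product: 3 ethyl 8-methyl-2,4-dioxonon-7-enoate
Conditions: LiN(SiMe3)2 (1.1 equiv), THF, −78 °C; 2 (1.2 equiv), −78 °C → rt; aq. HCl (1 M), 0 °C
Reagents that add atoms: none
Why: Crossed Claisen condensation in which the kinetic lithium enolate forms at the methyl group of the methyl ketone and is acylated by the non-enolisable oxalate, the released ethoxide converting the product into its stable enolate and so preventing a second acylation.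

Step 2
Reactants: 4 methyl 2,4-dihydroxybenzoate
Product: 5 methyl 2,4-bis(methoxymethoxy)benzoate
Conditions: NaH (2.5 equiv), MOMCl (2.6 equiv), DMF, 0 °C → rt
Reagents that add atoms: chloromethyl methyl ether, COCCl
Why: Williamson-type O-alkylation of both phenoxides (NaH also breaks the hydrogen bond of the 2-OH to the ester) gives base-stable acetals that will keep the ring B oxygens from reacting with the ketene of step 8.

Step 3
Reactants: 3 ethyl 8-methyl-2,4-dioxonon-7-enoate; 5 methyl 2,4-bis(methoxymethoxy)benzoate
Product: 6 ethyl 5-[2,4-bis(methoxymethoxy)benzoyl]-8-methyl-2,4-dioxonon-7-enoate (racemic, largely enolised)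
Conditions: 3 (2.2 equiv), LiN(i-Pr)2 (4.4 equiv), THF, −78 → −20 °C; 5 (1.0 equiv), −78 → 0 °C; aq. NH4Cl
Reagents that add atoms: none
Why: Claisen condensation of a doubly deprotonated β-dicarbonyl compound, in which the second deprotonation of 3 can only occur at C5 and this most basic carbon is acylated by the aryl ester, while the second equivalent of the dianion takes up the proton of the more acidic triketone so that no free amide base remains; the new centre at C5 is racemic and becomes sp2 in step 4.

Step 4
Reactants: 6 ethyl 5-[2,4-bis(methoxymethoxy)benzoyl]-8-methyl-2,4-dioxonon-7-enoate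
Product: 7 ethyl 6-[2,4-bis(methoxymethoxy)phenyl]-5-(3-methylbut-2-en-1-yl)-4-oxo-4H-pyran-2-carboxylate
Conditions: PPh3 (2.0 equiv), CCl4 (4 equiv), Et3N (2.0 equiv), MeCN, 0 °C → rt
Reagents that add atoms: none
Why: Appel-type cyclodehydration of a 1,3,5-tricarbonyl compound, in which one terminal enol oxygen is activated by the phosphonium reagent and the other closes the 4-pyranone by 6-endo addition–elimination under non-acidic conditions, so that the prenyl group (which would cyclise onto an enol in acid) and the MOM ethers are spared, and either direction of closure gives the same pyranone.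

Step 5
Reactants: 7 ethyl 6-[2,4-bis(methoxymethoxy)phenyl]-5-(3-methylbut-2-en-1-yl)-4-oxo-4H-pyran-2-carboxylate
Product: 8 6-[2,4-bis(methoxymethoxy)phenyl]-5-(3-methylbut-2-en-1-yl)-4-oxo-4H-pyran-2-carboxylic acid
Conditions: LiOH·H2O (1.3 equiv), THF–H2O (3:1), 0 °C; aq. HCl (0.5 M) to pH 3, 0 °C
Reagents that add atoms: lithium hydroxide, [Li+].[OH-]
Why: Saponification of an ester that is activated by the ring oxygen and the vinylogous carbonyl group should be fast at 0 °C with little excess hydroxide, so that the γ-pyrone is not opened, and the brief cold acidification leaves the MOM ethers intact.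

Step 6
Reactants: 8 6-[2,4-bis(methoxymethoxy)phenyl]-5-(3-methylbut-2-en-1-yl)-4-oxo-4H-pyran-2-carboxylic acid
Product: 10 2-[2,4-bis(methoxymethoxy)phenyl]-6-(diazoacetyl)-3-(3-methylbut-2-en-1-yl)-4H-pyran-4-one, via acyl chloride 9 (not isolated)
Conditions: Me2C=C(Cl)NMe2 (1.2 equiv), CH2Cl2, 0 °C; then CH2N2 (1.3 equiv, Et2O), Et3N (1.1 equiv), THF, −20 → 0 °C
Reagents that add atoms: diazomethane, C=[N+]=[N-]
Why: Acylation of diazomethane by the acyl chloride 9, made under neutral conditions that spare the MOM ethers (first stage of the Arndt–Eistert sequence), with Et3N as HCl acceptor (safe because 9 has no α-hydrogen) and with little excess diazomethane at low temperature to limit dipolar cycloaddition to the pyranone C5=C6 bond.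

Step 7
Reactants: 11 2-chloro-1,1-dimethoxyethane
Product: 12 methoxyethyne (methoxyacetylene)
Conditions: NaNH2 (3.1 equiv), liquid NH3, −33 °C; cold aq. NaCl, −70 °C; distillation (bp 23 °C) into cold ClCH2CH2Cl
Reagents that add atoms: none
Why: Twofold base-induced 1,2-elimination of methanol and of HCl gives the sodium alkynide, which is protonated on quenching; this is the standard preparation of simple alkoxyacetylenes.

Step 8
Reactants: 10 2-[2,4-bis(methoxymethoxy)phenyl]-6-(diazoacetyl)-3-(3-methylbut-2-en-1-yl)-4H-pyran-4-one; 12 methoxyethyne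
Product: 17 2-[2,4-bis(methoxymethoxy)phenyl]-5-hydroxy-7-methoxy-3-(3-methylbut-2-en-1-yl)-4H-chromen-4-one, via pyranonylketene 13 (not isolated), via methoxycyclobutenone 14 (not isolated), via dienylketene 15 (not isolated), via cyclohexadienone 16 (not isolated)
Conditions: 12 (4 equiv), ClCH2CH2Cl (degassed, 0.05 M), hν (350 nm, Pyrex), 5 °C, closed vessel; then 80 °C
Reagents that add atoms: none
Why: Light expels N2 from 10 and the pyranonyl group migrates (Wolff rearrangement) to give ketene 13, whose carbonyl carbon is attacked by the nucleophilic CH terminus of the ynol ether, so that the [2+2] cycloaddition gives only cyclobutenone 14; reversible conrotatory four-electron opening of 14 (light or 80 °C) gives dienylketene 15, whose isomer with the pyranone cis to the ketene undergoes six-electron electrocyclisation onto the unsubstituted C5 of the pyranone (the future C4a), and enolisation of the doubly activated C4a–H of 16 gives the phenol. The closest known reaction type is the Danheiser benzannulation of α,β-unsaturated and heteroaryl diazomethyl ketones with alkoxy- and siloxyacetylenes, here applied to a γ-pyrone. Ring A is the only ring closed, by a thermal six-electron electrocyclisation (C4a–C5) that follows the formation of C5–C6 and C7–C8 in the cycloaddition, and it is aromatised by tautomerisation without an oxidant. No stereocentre is set: those of 14 and 16 disappear on ring opening and enolisation. The step needs regioselectivity (OH on C5, OMe on C7, H on C6 and C8) and chemoselectivity (ynol ether before the prenyl alkene): the first is secured by the polarity of the ketene–ynol ether pair and by C5 being the only carbon next to the ketene-bearing C6 of the pyranone (the future C8a), the second by the much higher ketenophilicity of the ynol ether and by the prenyl group lying across the ring, out of reach. The MOM ethers keep the ring B oxygens from adding to the ketene, and the new 5-OH, chelated to C4=O, should be a poor ketene trap.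

Step 9
Reactants: 17 2-[2,4-bis(methoxymethoxy)phenyl]-5-hydroxy-7-methoxy-3-(3-methylbut-2-en-1-yl)-4H-chromen-4-one
Product: 18 2-(2,4-dihydroxyphenyl)-5-hydroxy-7-methoxy-3-(3-methylbut-2-en-1-yl)-4H-chromen-4-one
Conditions: HCl (1.25 M in MeOH), MeOH, 0 °C → rt
Reagents that add atoms: none
Why: Acid-catalysed transacetalisation of the two aryl MOM ethers to dimethoxymethane in dilute acid at or below room temperature, where the acetal oxygens are protonated far faster than the trisubstituted alkene, the methyl ether at O7 is inert, and the only ring that the 2′-OH could form with the prenyl group would be eight-membered.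

Compound list
1 | 6-methylhept-5-en-2-one | CC(=O)CCC=C(C)C | starting material
2 | diethyl oxalate | CCOC(=O)C(=O)OCC | starting material
3 | ethyl 8-methyl-2,4-dioxonon-7-enoate | CCOC(=O)C(=O)CC(=O)CCC=C(C)C | intermediate
4 | methyl 2,4-dihydroxybenzoate | COC(=O)c1ccc(O)cc1O | starting material
5 | methyl 2,4-bis(methoxymethoxy)benzoate | COCOc1ccc(C(=O)OC)c(OCOC)c1 | intermediate
6 | ethyl 5-[2,4-bis(methoxymethoxy)benzoyl]-8-methyl-2,4-dioxonon-7-enoate (racemic, enolised) | CCOC(=O)C(=O)CC(=O)C(CC=C(C)C)C(=O)c1ccc(OCOC)cc1OCOC | intermediate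
7 | ethyl 6-[2,4-bis(methoxymethoxy)phenyl]-5-(3-methylbut-2-en-1-yl)-4-oxo-4H-pyran-2-carboxylate | CCOC(=O)c1cc(=O)c(CC=C(C)C)c(-c2ccc(OCOC)cc2OCOC)o1 | intermediate
8 | 6-[2,4-bis(methoxymethoxy)phenyl]-5-(3-methylbut-2-en-1-yl)-4-oxo-4H-pyran-2-carboxylic acid | OC(=O)c1cc(=O)c(CC=C(C)C)c(-c2ccc(OCOC)cc2OCOC)o1 | intermediate
9 | 6-[2,4-bis(methoxymethoxy)phenyl]-5-(3-methylbut-2-en-1-yl)-4-oxo-4H-pyran-2-carbonyl chloride | ClC(=O)c1cc(=O)c(CC=C(C)C)c(-c2ccc(OCOC)cc2OCOC)o1 | intermediate (not isolated)
10 | 2-[2,4-bis(methoxymethoxy)phenyl]-6-(diazoacetyl)-3-(3-methylbut-2-en-1-yl)-4H-pyran-4-one | [N-]=[N+]=CC(=O)c1cc(=O)c(CC=C(C)C)c(-c2ccc(OCOC)cc2OCOC)o1 | intermediate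
11 | 2-chloro-1,1-dimethoxyethane | COC(CCl)OC | starting material
12 | methoxyethyne (methoxyacetylene) | COC#C | intermediate
13 | 2-{6-[2,4-bis(methoxymethoxy)phenyl]-5-(3-methylbut-2-en-1-yl)-4-oxo-4H-pyran-2-yl}ethen-1-one (pyranonylketene) | O=C=Cc1cc(=O)c(CC=C(C)C)c(-c2ccc(OCOC)cc2OCOC)o1 | intermediate (not isolated)
14 | rac-4-{6-[2,4-bis(methoxymethoxy)phenyl]-5-(3-methylbut-2-en-1-yl)-4-oxo-4H-pyran-2-yl}-3-methoxycyclobut-2-en-1-one | COC1=CC(=O)C1c1cc(=O)c(CC=C(C)C)c(-c2ccc(OCOC)cc2OCOC)o1 | intermediate (not isolated)
15 | (3E)-4-{6-[2,4-bis(methoxymethoxy)phenyl]-5-(3-methylbut-2-en-1-yl)-4-oxo-4H-pyran-2-yl}-3-methoxybuta-1,3-dien-1-one (pyranone cis to the ketene carbon) | O=C=C/C(OC)=C\c1cc(=O)c(CC=C(C)C)c(-c2ccc(OCOC)cc2OCOC)o1 | intermediate (not isolated)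
16 | rac-2-[2,4-bis(methoxymethoxy)phenyl]-7-methoxy-3-(3-methylbut-2-en-1-yl)-4aH-chromene-4,5-dione | COC1=CC(=O)C2C(=O)C(CC=C(C)C)=C(c3ccc(OCOC)cc3OCOC)OC2=C1 | intermediate (not isolated)
17 | 2-[2,4-bis(methoxymethoxy)phenyl]-5-hydroxy-7-methoxy-3-(3-methylbut-2-en-1-yl)-4H-chromen-4-one | COCOc1ccc(-c2oc3cc(OC)cc(O)c3c(=O)c2CC=C(C)C)c(OCOC)c1 | intermediate
18 | 2-(2,4-dihydroxyphenyl)-5-hydroxy-7-methoxy-3-(3-methylbut-2-en-1-yl)-4H-chromen-4-one | COc1cc(O)c2c(=O)c(CC=C(C)C)c(-c3ccc(O)cc3O)oc2c1 | target

Total step count: 9. Longest linear sequence: 7 steps (steps 1, 3, 4, 5, 6, 8 and 9); steps 2 and 7 are side branches.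

Steps most likely to fail

Step 8. The photolysis could be diverted by light absorption of the γ-pyrone and flavone chromophores, or the ketene could dimerise faster than it is trapped if the volatile alkyne escapes. The fallback would generate the same ketene in the dark by dehydrochlorination. Setting out from 10, a Wolff rearrangement catalysed by silver benzoate (PhCO2Ag, Et3N, THF–H2O, rt, dark) would give the homologous (4-oxo-4H-pyran-2-yl)acetic acid F1. Me2C=C(Cl)NMe2 would convert it into the (4-oxo-4H-pyran-2-yl)acetyl chloride F2. Slow addition of Et3N to F2 and 12 in CH2Cl2 at 0 °C would form ketene 13 and, by cycloaddition, cyclobutenone 14, where the route is rejoined and 14 is heated to 17.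

Step 3. The C5 carbanion of doubly deprotonated 3 could attack its own ester group (Dieckmann-type closure to a cyclopentanetrione), or the electron-rich, ortho-substituted ester 5 could be acylated too slowly. The fallback would reverse the order of the two Claisen condensations. Setting out from 5, condensation with acetone (NaH, THF, reflux) would give the 1-arylbutane-1,3-dione F3. C-Alkylation with 1-bromo-3-methylbut-2-ene (K2CO3, acetone) would give the 2-prenyl-1,3-dione F4. Double deprotonation of F4 (LiN(i-Pr)2, 2.2 equiv, THF, −78 °C) and acylation of its terminal carbon with diethyl oxalate 2 would give 6, where the route is rejoined.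

Step 6. Diazomethane could add as a 1,3-dipole to the electron-poor C5=C6 bond of the pyranone, or the acid could end as its methyl ester. The fallback would introduce the diazo group by diazo transfer to a methyl ketone. Setting out from 8 by way of 9, MeNHOMe·HCl and pyridine would give the N-methoxy-N-methylamide F5, and MeMgBr (THF, −78 °C) would give the 6-acetylpyranone F6. Its lithium enolate (LiN(SiMe3)2, THF, −78 °C) would be trifluoroacetylated with CF3CO2CH2CF3 to the trifluoromethyl 1,3-diketone F7, which would not be isolated. MsN3, Et3N and H2O in MeCN would then give 10 by detrifluoroacetylative diazo transfer, where the route is rejoined.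

Further compounds
F1 | step 8 | 2-{6-[2,4-bis(methoxymethoxy)phenyl]-5-(3-methylbut-2-en-1-yl)-4-oxo-4H-pyran-2-yl}acetic acid | OC(=O)Cc1cc(=O)c(CC=C(C)C)c(-c2ccc(OCOC)cc2OCOC)o1
F2 | step 8 | 2-{6-[2,4-bis(methoxymethoxy)phenyl]-5-(3-methylbut-2-en-1-yl)-4-oxo-4H-pyran-2-yl}acetyl chloride | ClC(=O)Cc1cc(=O)c(CC=C(C)C)c(-c2ccc(OCOC)cc2OCOC)o1
F3 | step 3 | 1-[2,4-bis(methoxymethoxy)phenyl]butane-1,3-dione | CC(=O)CC(=O)c1ccc(OCOC)cc1OCOC
F4 | step 3 | 1-[2,4-bis(methoxymethoxy)phenyl]-2-(3-methylbut-2-en-1-yl)butane-1,3-dione (racemic, enolised) | CC(=O)C(CC=C(C)C)C(=O)c1ccc(OCOC)cc1OCOC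
F5 | step 6 | 6-[2,4-bis(methoxymethoxy)phenyl]-N-methoxy-N-methyl-5-(3-methylbut-2-en-1-yl)-4-oxo-4H-pyran-2-carboxamide | CON(C)C(=O)c1cc(=O)c(CC=C(C)C)c(-c2ccc(OCOC)cc2OCOC)o1
F6 | step 6 | 6-acetyl-2-[2,4-bis(methoxymethoxy)phenyl]-3-(3-methylbut-2-en-1-yl)-4H-pyran-4-one | CC(=O)c1cc(=O)c(CC=C(C)C)c(-c2ccc(OCOC)cc2OCOC)o1
F7 | step 6 | 1-{6-[2,4-bis(methoxymethoxy)phenyl]-5-(3-methylbut-2-en-1-yl)-4-oxo-4H-pyran-2-yl}-4,4,4-trifluorobutane-1,3-dione | FC(F)(F)C(=O)CC(=O)c1cc(=O)c(CC=C(C)C)c(-c2ccc(OCOC)cc2OCOC)o1
A1 | direct plan | rac-1-[2,4-bis(methoxymethoxy)phenyl]-5-methylhex-4-en-2-yn-1-ol | COCOc1ccc(C(O)C#CC=C(C)C)c(OCOC)c1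
A2 | direct plan | 2-hydroxy-4,6-dimethoxybenzaldehyde | COc1cc(O)c(C=O)c(OC)c1
A3 | direct plan | rac-2-({1-[2,4-bis(methoxymethoxy)phenyl]-5-methylhex-4-en-2-yn-1-yl}oxy)-4,6-dimethoxybenzaldehyde | COCOc1ccc(C(Oc2cc(OC)cc(OC)c2C=O)C#CC=C(C)C)c(OCOC)c1
A4 | direct plan | 2-[2,4-bis(methoxymethoxy)phenyl]-5,7-dimethoxy-3-(3-methylbut-2-en-1-yl)-4H-chromen-4-one | COCOc1ccc(-c2oc3cc(OC)cc(OC)c3c(=O)c2CC=C(C)C)c(OCOC)c1
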